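**Plan**

1. Cuts: after the 3'-O–Si bond, ring A is opened at C4a–C5, C5–C6 and C7–C8. This leaves methoxyacetylene (C6, C7, 7-OMe) and a vinylketene on ring C, with C5 as the ketene carbonyl carbon and C8 with its prenyl group as the ketene alpha carbon. C8–C8a is cut next (conjugate addition of a 5-methylhex-4-enoate unit), and ring C last at C2–C3 and O1–C8a (hetero-Diels–Alder).
2. Enabling feature: the ring A/ring C fusion bond C4a=C8a, with O1 on C8a and the C4 ketone on C4a, is also the enol ether double bond of a 2-aryl-2,3-dihydro-4H-pyran-4-one, so it can act as the vinyl arm of a vinylketene. The run C5(OH)–C6(H)–C7(OMe)–C8(prenyl) is what ketene carbon + HC≡C–OMe + ketene alpha carbon deliver, so 8- versus 6-prenyl and the three oxygen positions follow from connectivity.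
3. Ring order: ring B is bought (isovanillin), ring C is closed first, a transient cyclobutenone follows, and ring A is closed last.
4. Stereochemistry: C2 is the only stereocentre. It is set as S by a BINOL–titanium catalysed hetero-Diels–Alder reaction and then passes only through cold, neutral or tertiary-amine conditions.
5. Design point: the side-chain carboxyl is carried as a silyl ester, so the ketene precursor is made without late hydrolysis and without freeing the decarboxylation-prone vinylogous beta-keto acid.

Key step: step 10

Remark: flavanone numbering (O1, C2, C3, C4, C4a, C5 to C8, C8a) is used for the corresponding atoms of every intermediate. Ar = 4-methoxy-3-(triisopropylsilyloxy)phenyl.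

Assumption: (S)-BINOL is taken to give the 2S series, by analogy with related BINOL–titanium additions to aromatic aldehydes. The absolute configuration of the hetero-Diels–Alder product is checked, and the mirror-image ligand is used if the sense proves opposite.

Step 1
Reactants: 1 isovanillin (3-hydroxy-4-methoxybenzaldehyde)
Product: 2 4-methoxy-3-(triisopropylsilyloxy)benzaldehyde
Conditions: TIPSCl, imidazole, DMF, rt
Reagents that add atoms: chlorotriisopropylsilane (TIPSCl), CC(C)[Si](Cl)(C(C)C)C(C)C
Why: Standard imidazole-promoted O-silylation of a phenol; the bulky aryl silyl ether should withstand silyl triflate, Pd(OAc)2, oxalyl chloride and heat, yet fall to buffered fluoride at the end.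

Step 2
Reactants: 2 4-methoxy-3-(triisopropylsilyloxy)benzaldehyde; 3 Danishefsky diene, (E)-1-methoxy-3-(trimethylsilyloxy)buta-1,3-diene
Product: 5 (S)-2-Ar-2,3-dihydro-4H-pyran-4-one, via silylated aldol adduct 4 (not isolated)
Conditions: (S)-BINOL (20 mol %), Ti(OiPr)4 (10 mol %), 4 Å MS, Et2O, −20 °C; then TFA, CH2Cl2, 0 °C, short contact; ee checked by chiral HPLC, recrystallisation if needed
Reagents that add atoms: none
Why: Catalytic enantioselective hetero-Diels–Alder reaction in its stepwise Mukaiyama aldol/cyclisation form, in which the chiral titanium complex shields one aldehyde face so that the diene terminus (C3) adds to give the S carbinol centre, and brief acid then joins O1 to C8a with loss of methanol without touching the C2–O bond.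

Step 3
Reactants: 6 2-methylbut-3-en-2-ol; 7 trimethyl orthoacetate
Product: 9 methyl 5-methylhex-4-enoate, via mixed ketene acetal 8 (not isolated)
Conditions: EtCO2H (cat.), neat, 120–140 °C, MeOH distilled off
Reagents that add atoms: none
Why: Johnson orthoester Claisen rearrangement, in which alcohol exchange and loss of methanol give the allyl ketene acetal whose (3,3) shift builds the prenyl-CH2-CO2Me chain, with no alkene geometry to control because the new double bond ends in a gem-dimethyl group.

Step 4
Reactants: 9 methyl 5-methylhex-4-enoate
Product: 10 5-methylhex-4-enoic acid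
Conditions: LiOH, THF/H2O, rt; then dilute HCl to pH 3
Reagents that add atoms: lithium hydroxide, [Li+].[OH-]
Why: Ordinary saponification, placed here on a robust small fragment so that no ester has to be hydrolysed later beside the base- and acid-sensitive ring C.

Step 5
Reactants: 10 5-methylhex-4-enoic acid
Product: 12 1,1-bis(tert-butyldimethylsilyloxy)-5-methylhexa-1,4-diene, via dilithium enediolate 11 (not isolated)
Conditions: LiN(iPr)2 (2.2 equiv), THF, −78 to 0 °C; TBSCl (2.3 equiv), DMPU, −78 °C to rt; pentane, filtration, bulb-to-bulb distillation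
Reagents that add atoms: tert-butyldimethylsilyl chloride (TBSCl), CC(C)(C)[Si](C)(C)Cl
Why: Known formation of a bis-silyl ketene acetal by double deprotonation of a carboxylic acid and O,O-silylation, in which the hindered chlorosilane favours oxygen over carbon and the two identical siloxy groups remove any ketene acetal geometry.

Step 6
Reactants: 5 (S)-2-Ar-2,3-dihydro-4H-pyran-4-one; 12 1,1-bis(tert-butyldimethylsilyloxy)-5-methylhexa-1,4-diene
Product: 13 tert-butyldimethylsilyl 2-[(6S)-6-Ar-4-(tert-butyldimethylsilyloxy)-5,6-dihydro-2H-pyran-2-yl]-5-methylhex-4-enoate (mixture at C8a and C8)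
Conditions: TBSOTf (10 mol %), 2,6-di-tert-butylpyridine (10 mol %), CH2Cl2, −78 °C; Et3N quench, Et3N-deactivated silica
Reagents that add atoms: none
Why: Mukaiyama–Michael addition, well known for silyl ketene acetals and 2,3-dihydro-4H-pyran-4-ones, in which the silyl triflate activates the C4 carbonyl, the ketene acetal attacks C8a and silyl transfer closes the cycle and fixes the enol silane at C4=C4a, while the new centres at C8a and C8 need no control because both become sp2 later, and low temperature plus a proton scavenger keep the 4-methoxybenzylic C2–O1 bond from ionising.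

Step 7
Reactants: 13 conjugate adduct (C4 enol silane, silyl ester)
Product: 14 tert-butyldimethylsilyl 2-[(2S)-2-Ar-4-oxo-3,4-dihydro-2H-pyran-6-yl]-5-methylhex-4-enoate (mixture at C8)
Conditions: Pd(OAc)2 (1.1 equiv), MeCN/CH2Cl2, rt; filtration through Celite, rapid chromatography
Reagents that add atoms: none
Why: Saegusa–Ito oxidation, in which palladation of the enol silane at C4a is followed by beta-hydride elimination for which only the C8a–H is available, so the C4a=C8a bond should return regiospecifically, the C8a centre is erased, and the trisubstituted prenyl alkene and the two remaining silyl groups are left alone.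

Step 8
Reactants: 14 silyl ester of the 6-substituted dihydropyranone
Product: 15 2-[(2S)-2-Ar-4-oxo-3,4-dihydro-2H-pyran-6-yl]-5-methylhex-4-enoyl chloride (mixture at C8)
Conditions: (COCl)2 (1.1 equiv), DMF (cat.), CH2Cl2, 0 °C to rt; volatiles removed under high vacuum, used at once
Reagents that add atoms: oxalyl chloride, ClC(=O)C(=O)Cl
Why: Known direct conversion of tert-butyldimethylsilyl esters into acid chlorides by chloroiminium activation, in which silicon leaves as the chlorosilane so that no HCl, water or free acid appears, sparing the prenyl alkene and the C2–O1 bond and avoiding decarboxylation.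

Step 9
Reactants: 16 chloroacetaldehyde dimethyl acetal (2-chloro-1,1-dimethoxyethane)
Product: 18 methoxyacetylene, via sodium methoxyacetylide 17 (not isolated)
Conditions: NaNH2 (3 equiv), liquid NH3, −33 °C; NH3 evaporated; cold saturated aqueous NaCl; product distilled into toluene at −78 °C and kept cold
Reagents that add atoms: none
Why: Established preparation of alkoxyacetylenes from chloroacetals by two successive amide-induced eliminations (methanol, then HCl), with the third equivalent of base holding the volatile product as its sodium salt until the quench.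

Step 10
Reactants: 15 acid chloride; 18 methoxyacetylene
Product: 23 (S)-5-hydroxy-7-methoxy-2-Ar-8-(3-methylbut-2-enyl)chroman-4-one (3'-O-triisopropylsilyl ether of the target), via vinylketene 19 (not isolated), via cyclobutenone 20 (not isolated), via dienylketene 21 (not isolated), via cyclohexadienone 22 (not isolated)
Conditions: 18 (5 equiv), toluene, −20 °C, iPr2NEt (1.0 equiv) added slowly, then 0 °C to rt; cold filtration through a short silica pad and purge of excess 18; then dilute toluene, 100–110 °C
Reagents that add atoms: none
Why: Proposed new method: iPr2NEt removes the C8–H of 15, which is acidified by both the acyl chloride and the vinylogous ester, and loss of chloride gives the prenyl(pyranonyl)ketene 19; the unsubstituted, nucleophilic carbon of 18 (future C6) attacks the ketene carbonyl carbon (future C5) and the methoxy-bearing carbon (C7) then bonds to C8, so that the four-membered ring of 20 is closed by a polar (2+2) cycloaddition across the ketene C=C bond. On heating, 20 opens by reversible conrotatory 4π cleavage of the C5–C8 bond to dienylketene 21, ring A is closed by a 6π electrocyclisation that joins C5 to C4a (the enol ether beta carbon of ring C, whose inward substituent is only hydrogen), and the C4a–H of dienone 22, flanked by two carbonyl groups, shifts to oxygen to give the chelated 5-OH phenol 23. The closest known reaction type is the Danheiser benzannulation of vinylketenes with alkoxyalkynes, backed by the known synthesis of 3-alkoxycyclobutenones from amine-generated ketenes and the known thermal rearrangement of 4-alkenylcyclobutenones to phenols; new are the C4a=C8a bond of a dihydropyranone as the vinyl partner and dehydrochlorination as the ketene source for this annulation. No lasting stereocentre is formed, since the quaternary carbon of 20 and C4a of 22 both end up sp2, and C2 is a spectator that stays safe because salt and residual amine are removed before the neutral thermal stage. Regiocontrol comes from polarity and connectivity: the ynol ether polarisation places OMe on C7 next to the prenyl-bearing C8, C4a is the only atom that can complete a six-membered carbocycle, and lactonisation through the C4 carbonyl oxygen is excluded because ring C holds C4 trans to C8 across C4a=C8a. The ring opening must turn the pyranonyl group inward and the prenyl group outward, which fits the outward preference of alkyl donors, and since the opening is reversible the wrongly turned ketene, whose only exit is a slower (2+2) addition to the prenyl double bond, should drain back through 20 into the fast 6π channel.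

Step 11
Reactants: 23 3'-O-triisopropylsilyl ether of the target
Product: 24 (2S)-5-hydroxy-2-(3-hydroxy-4-methoxyphenyl)-7-methoxy-8-(3-methylbut-2-enyl)-2,3-dihydro-4H-chromen-4-one (target)
Conditions: Bu4NF (1.1 equiv), AcOH (1.1 equiv), THF, 0 °C
Reagents that add atoms: none
Why: Fluoride-induced cleavage of an aryl silyl ether, buffered with acetic acid so that no free phenoxide or basic fluoride can trigger retro-oxa-Michael opening to the chalcone and racemise C2.

**Compound list**

1 | isovanillin | COc1ccc(C=O)cc1O | starting material
2 | 4-methoxy-3-(triisopropylsilyloxy)benzaldehyde | COc1ccc(C=O)cc1O[Si](C(C)C)(C(C)C)C(C)C | intermediate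
3 | Danishefsky diene | CO/C=C/C(=C)O[Si](C)(C)C | starting material
4 | (S,E)-5-Ar-1-methoxy-5-(trimethylsilyloxy)pent-1-en-3-one | COc1ccc([C@H](CC(=O)/C=C/OC)O[Si](C)(C)C)cc1O[Si](C(C)C)(C(C)C)C(C)C | intermediate
5 | (S)-2-Ar-2,3-dihydro-4H-pyran-4-one | COc1ccc([C@@H]2CC(=O)C=CO2)cc1O[Si](C(C)C)(C(C)C)C(C)C | intermediate
6 | 2-methylbut-3-en-2-ol | CC(C)(O)C=C | starting material
7 | trimethyl orthoacetate | CC(OC)(OC)OC | starting material
8 | 3-(1-methoxyethenyloxy)-3-methylbut-1-ene (mixed ketene acetal) | C=C(OC)OC(C)(C)C=C | intermediate
9 | methyl 5-methylhex-4-enoate | COC(=O)CCC=C(C)C | intermediate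
10 | 5-methylhex-4-enoic acid | OC(=O)CCC=C(C)C | intermediate
11 | dilithium enediolate of 5-methylhex-4-enoic acid | [Li+].[Li+].[O-]C([O-])=CCC=C(C)C | intermediate
12 | 1,1-bis(tert-butyldimethylsilyloxy)-5-methylhexa-1,4-diene | CC(C)=CCC=C(O[Si](C)(C)C(C)(C)C)O[Si](C)(C)C(C)(C)C | intermediate
13 | conjugate adduct, C4 TBS enol ether and TBS ester, 2S, mixture at C8a and C8 | COc1ccc([C@@H]2CC(O[Si](C)(C)C(C)(C)C)=CC(C(CC=C(C)C)C(=O)O[Si](C)(C)C(C)(C)C)O2)cc1O[Si](C(C)C)(C(C)C)C(C)C | intermediate
14 | 6-substituted (2S)-dihydropyranone TBS ester, mixture at C8 | COc1ccc([C@@H]2CC(=O)C=C(C(CC=C(C)C)C(=O)O[Si](C)(C)C(C)(C)C)O2)cc1O[Si](C(C)C)(C(C)C)C(C)C | intermediate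
15 | corresponding acid chloride, mixture at C8 | COc1ccc([C@@H]2CC(=O)C=C(C(CC=C(C)C)C(=O)Cl)O2)cc1O[Si](C(C)C)(C(C)C)C(C)C | intermediate
16 | chloroacetaldehyde dimethyl acetal | COC(CCl)OC | starting material
17 | sodium methoxyacetylide | COC#[C-].[Na+] | intermediate
18 | methoxyacetylene | COC#C | intermediate
19 | 2-[(2S)-2-Ar-4-oxo-3,4-dihydro-2H-pyran-6-yl]-5-methylhexa-1,4-dien-1-one (vinylketene) | COc1ccc([C@@H]2CC(=O)C=C(C(CC=C(C)C)=C=O)O2)cc1O[Si](C(C)C)(C(C)C)C(C)C | intermediate
20 | 3-methoxy-4-(3-methylbut-2-enyl)-4-[(2S)-2-Ar-4-oxo-3,4-dihydro-2H-pyran-6-yl]cyclobut-2-en-1-one, mixture at the quaternary carbon | COc1ccc([C@@H]2CC(=O)C=C(C3(CC=C(C)C)C(=O)C=C3OC)O2)cc1O[Si](C(C)C)(C(C)C)C(C)C | intermediate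
21 | 3-methoxy-7-methyl-4-[(2S)-2-Ar-4-oxo-3,4-dihydro-2H-pyran-6-yl]octa-1,3,6-trien-1-one, ketene and pyranonyl group on the same side of C7=C8 | COc1ccc([C@@H]2CC(=O)C=C(/C(CC=C(C)C)=C(OC)\C=C=O)O2)cc1O[Si](C(C)C)(C(C)C)C(C)C | intermediate
22 | (2S)-2-Ar-7-methoxy-8-(3-methylbut-2-enyl)-2,3-dihydro-4aH-chromene-4,5-dione (4a-H keto tautomer of 23) | COc1ccc([C@@H]2CC(=O)C3C(=O)C=C(OC)C(CC=C(C)C)=C3O2)cc1O[Si](C(C)C)(C(C)C)C(C)C | intermediate
23 | 3'-O-triisopropylsilyl ether of the target | COc1ccc([C@@H]2CC(=O)c3c(O)cc(OC)c(CC=C(C)C)c3O2)cc1O[Si](C(C)C)(C(C)C)C(C)C | intermediate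
24 | CNP0228678.1, (2S)-5,3'-dihydroxy-7,4'-dimethoxy-8-prenylflavanone | COc1ccc([C@@H]2CC(=O)c3c(O)cc(OC)c(CC=C(C)C)c3O2)cc1O | target

Total step count: 11.
Longest linear sequence: 8 steps (3, 4, 5, 6, 7, 8, 10, 11).

**Steps most likely to fail**

**Step 10.**
- What may go wrong: amine-induced dimerisation or oligomerisation of the ketene may outrun its capture by the ynol ether. Ring opening may proceed with the wrong sense of rotation, followed by capture of the ketene by the prenyl double bond. The 6π closure onto an enol ether carbon that also carries an acyl group may be sluggish.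
- Fallback: established flavanone chemistry from 1 back to 24.
- 1 is protected with MOMCl/iPr2NEt as 4-methoxy-3-(methoxymethoxy)benzaldehyde F1.
- Commercial 2',6'-dihydroxy-4'-methoxyacetophenone is C-prenylated (prenyl bromide, aqueous KOH) to 1-[2,6-dihydroxy-4-methoxy-3-(3-methylbut-2-enyl)phenyl]ethanone F2.
- The less hindered hydroxyl of F2, the one remote from the prenyl group, is capped with one equivalent of MOMCl to give 1-[2-hydroxy-4-methoxy-6-(methoxymethoxy)-3-(3-methylbut-2-enyl)phenyl]ethanone F3.
- Claisen–Schmidt condensation of F1 with F3 (KOH, EtOH) gives the 2'-hydroxychalcone F4. Only the hydroxyl next to the prenyl group is free in F4, so oxa-Michael closure (NaOAc, EtOH, reflux) can give only the 8-prenyl isomer, the racemic bis-MOM flavanone F5.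
- HCl in MeOH removes both MOM groups to give the racemic target F6. Preparative HPLC on a chiral stationary phase delivers 24, and the unwanted antipode is racemised through the chalcone with mild base and recycled.

**Step 8.**
- What may go wrong: the chloroiminium reagent may attack the nucleophilic carbonyl oxygen of the vinylogous ester in ring C. HCl may also be lost prematurely, with self-condensation during concentration.
- Fallback: from 14 back to 15. The silyl ester is hydrolysed with AcOH/THF/H2O at 0 °C to the free acid 2-[(2S)-2-Ar-4-oxo-3,4-dihydro-2H-pyran-6-yl]-5-methylhex-4-enoic acid F7. This acid is kept cold, not stored, and treated at once with 1-chloro-N,N,2-trimethylprop-1-en-1-amine in CH2Cl2 at 0 °C. That neutral reagent gives 15 without a chloroiminium salt and without HCl.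

**Step 7.**
- What may go wrong: palladation of the hindered enol silane may be slow, allowing protodesilylation by the liberated acetic acid. The silyl ester may undergo acidolysis followed by decarboxylation. Beta-alkoxide elimination may open ring C, or the metal may be tied up by the prenyl alkene.
- Fallback: from 13 back to 14 by selenoxide elimination. PhSeCl in CH2Cl2 at −78 °C reacts with the enol silane, the most nucleophilic alkene present, to give the C4a phenylselanyl ketone F8. mCPBA at −78 °C oxidises selenium selectively to the selenoxide F9. Warming in the presence of iPr2NH brings about syn elimination towards the only beta hydrogen, C8a–H, to give 14 under non-acidic, metal-free conditions.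

**Further compounds**

F1 | step 10 | 4-methoxy-3-(methoxymethoxy)benzaldehyde | COCOc1cc(C=O)ccc1OC
F2 | step 10 | 1-[2,6-dihydroxy-4-methoxy-3-(3-methylbut-2-enyl)phenyl]ethanone | CC(=O)c1c(O)cc(OC)c(CC=C(C)C)c1O
F3 | step 10 | 1-[2-hydroxy-4-methoxy-6-(methoxymethoxy)-3-(3-methylbut-2-enyl)phenyl]ethanone | CC(=O)c1c(OCOC)cc(OC)c(CC=C(C)C)c1O
F4 | step 10 | (E)-2'-hydroxy-4,4'-dimethoxy-3,6'-bis(methoxymethoxy)-3'-prenylchalcone | COCOc1cc(/C=C/C(=O)c2c(OCOC)cc(OC)c(CC=C(C)C)c2O)ccc1OC
F5 | step 10 | racemic 7,4'-dimethoxy-5,3'-bis(methoxymethoxy)-8-prenylflavanone | COCOc1cc(C2CC(=O)c3c(OCOC)cc(OC)c(CC=C(C)C)c3O2)ccc1OC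
F6 | step 10 | racemic 5,3'-dihydroxy-7,4'-dimethoxy-8-prenylflavanone | COc1ccc(C2CC(=O)c3c(O)cc(OC)c(CC=C(C)C)c3O2)cc1O
F7 | step 8 | 2-[(2S)-2-Ar-4-oxo-3,4-dihydro-2H-pyran-6-yl]-5-methylhex-4-enoic acid | COc1ccc([C@@H]2CC(=O)C=C(C(CC=C(C)C)C(=O)O)O2)cc1O[Si](C(C)C)(C(C)C)C(C)C
F8 | step 7 | C4a phenylselanyl tetrahydropyranone TBS ester | COc1ccc([C@@H]2CC(=O)C([Se]c3ccccc3)C(C(CC=C(C)C)C(=O)O[Si](C)(C)C(C)(C)C)O2)cc1O[Si](C(C)C)(C(C)C)C(C)C
F9 | step 7 | corresponding selenoxide | COc1ccc([C@@H]2CC(=O)C([Se](=O)c3ccccc3)C(C(CC=C(C)C)C(=O)O[Si](C)(C)C(C)(C)C)O2)cc1O[Si](C(C)C)(C(C)C)C(C)C
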